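Ring C is disconnected across C2–C3 and C4–C4a into an O-aryl oxocarbenium ion (O1=C2, bearing ring B) and ethoxyacetylene. The key step exploits two features: C2, an acetal carbon, ionises readily because O1 and the para oxygen of ring B stabilise the cation, and C4a of ring A, ortho to O1 and to one methoxy group and para to the other, is highly nucleophilic. In one operation a chiral acid ionises a racemic mixed acetal, the ynol ether adds at C2 and C4a closes ring C, setting the C2 stereocentre and the C4 oxidation level. The precursor is the O-methyl acetal joining 4-[2-(benzyloxy)benzyl]-3,5-dimethoxyphenol to 4-(benzyloxy)benzaldehyde.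

Key step: step 7

Assumption: the target is the 2R flavanone (at C2: O1 > ring B > C3 > H) and 14 and 15 carry the same descriptor; which antipode of the chiral acid gives 2R cannot be predicted with confidence, so it is not assigned in advance.

Design remarks: ring A is taken from 4-hydroxy-2,6-dimethoxybenzaldehyde 1, in which the carbon para to the phenol oxygen is already functionalised, so no ortho/para selectivity has to be controlled. Both free phenols of the target travel as benzyl ethers, which leave together with the C5 methyl group in the last step. The acetal keeps methoxy as leaving group, since its oxygen is the more basic acetal oxygen and should be engaged first by the acid; the methanol released is taken up by 5 Å molecular sieves.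

Step 1
Reactants: 1 4-hydroxy-2,6-dimethoxybenzaldehyde
Product: 2 2,6-dimethoxy-4-{[tri(propan-2-yl)silyl]oxy}benzaldehyde
Conditions: iPr3SiCl, imidazole, DMF, rt
Reagents that add atoms: chlorotri(propan-2-yl)silane, CC(C)[Si](Cl)(C(C)C)C(C)C
Why: Imidazole-promoted O-silylation of a phenol; the bulky silyl ether removes the acidic proton that would quench the Grignard reagent and deactivate the aldehyde, and it withstands organomagnesium reagents and CF3CO2H.

Step 2
Reactants: 2 2,6-dimethoxy-4-{[tri(propan-2-yl)silyl]oxy}benzaldehyde; 3 1-(benzyloxy)-2-bromobenzene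
Product: 5 rac-[2-(benzyloxy)phenyl](2,6-dimethoxy-4-{[tri(propan-2-yl)silyl]oxy}phenyl)methanol, via Grignard reagent 4 (not isolated)
Conditions: 3, Mg, THF, 40 °C; then 2, THF, 0 °C; H2O
Reagents that add atoms: none
Why: Grignard formation by magnesium insertion into the aryl bromide followed by 1,2-addition to the aldehyde; the carbinol centre is formed racemic and is erased in step 3.

Step 3
Reactants: 5 rac-[2-(benzyloxy)phenyl](2,6-dimethoxy-4-{[tri(propan-2-yl)silyl]oxy}phenyl)methanol
Product: 6 {4-[2-(benzyloxy)benzyl]-3,5-dimethoxyphenoxy}tri(propan-2-yl)silane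
Conditions: Et3SiH, CF3CO2H, CH2Cl2, −40 → 0 °C
Reagents that add atoms: none
Why: Ionic hydrogenation (acid-promoted deoxygenation with a silane): the acid ionises the carbinol to a diarylmethyl cation strongly stabilised by the trioxygenated ring and Et3SiH transfers hydride, while the benzyl ether and the aryl silyl ether should be untouched.

Step 4
Reactants: 6 {4-[2-(benzyloxy)benzyl]-3,5-dimethoxyphenoxy}tri(propan-2-yl)silane
Product: 7 4-[2-(benzyloxy)benzyl]-3,5-dimethoxyphenol
Conditions: Bu4NF, THF, 0 °C; H2O
Reagents that add atoms: none
Why: Fluoride-induced desilylation driven by the strong Si–F bond; no other group in 6 responds to fluoride.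

Step 5
Reactants: 8 4-(benzyloxy)benzaldehyde
Product: 9 1-(benzyloxy)-4-(dimethoxymethyl)benzene
Conditions: HC(OMe)3, MeOH, p-TsOH·H2O (cat.), rt; then Et3N
Reagents that add atoms: trimethyl orthoformate, COC(OC)OC; methanol, CO
Why: Acid-catalysed acetalisation, driven to completion by the orthoformate, which consumes the water formed.

Step 6
Reactants: 9 1-(benzyloxy)-4-(dimethoxymethyl)benzene; 7 4-[2-(benzyloxy)benzyl]-3,5-dimethoxyphenol
Product: 12 rac-1-(benzyloxy)-4-[{4-[2-(benzyloxy)benzyl]-3,5-dimethoxyphenoxy}(methoxy)methyl]benzene, via alpha-chloro ether 10 (not isolated), via sodium phenoxide 11 (not isolated)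
Conditions: 9, AcCl, ZnBr2 (cat.), CH2Cl2, 0 °C → rt, evaporate; 7, NaH, THF, 0 °C; combine at −78 → 0 °C; Et3N, aq NaHCO3; Et3N-deactivated silica
Reagents that add atoms: none
Why: Acetal–acyl chloride exchange (haloalkyl ether formation) gives the alpha-chloro ether, and the preformed phenoxide is alkylated at oxygen in a Williamson-type, SN1-like substitution; the medium stays basic so the acid-labile mixed acetal should survive, and it is formed racemic, which is all the next step needs.

Step 7
Reactants: 12 rac-1-(benzyloxy)-4-[{4-[2-(benzyloxy)benzyl]-3,5-dimethoxyphenoxy}(methoxy)methyl]benzene; 13 ethoxyacetylene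
Product: 14 (2R)-2-[4-(benzyloxy)phenyl]-6-[2-(benzyloxy)benzyl]-4-ethoxy-5,7-dimethoxy-2H-chromene
Conditions: 13 (3 equiv, solution in hexanes), 3,3'-bis(2,4,6-triisopropylphenyl)-1,1'-binaphthyl-2,2'-diyl N-(trifluoromethylsulfonyl)phosphoramide (10 mol%, the antipode that gives 2R being chosen by trial), 5 Å molecular sieves, toluene, −78 → −40 °C; then Et3N
Reagents that add atoms: none
Why: Proposed new method: the chiral acid protonates the methoxy oxygen of racemic 12 and methanol leaves, so that both enantiomers converge on one planar O-aryl oxocarbenium ion (stabilised by O1 and by the para-benzyloxy oxygen of ring B) paired with the chiral phosphoramide anion; the nucleophilic terminal carbon of 13 then adds to C2 (bond C2–C3), the ethoxy-stabilised vinyl cation (ketenium ion) so formed is attacked by C4a (bond C4–C4a), and loss of the arenium proton to the anion regenerates the acid. The closest known reaction type is the Lewis-acid-promoted oxa-Povarov reaction of such acetal-derived aryl oxocarbenium ions with alkenes to give chromans, combined with chiral-counter-anion control of additions to oxocarbenium ions and with arene capture of ketenium or keteniminium ions generated from ynol ethers and ynamides. Ring C is closed in a stepwise cationic [4+2] sense by intramolecular Friedel–Crafts alkenylation, a six-membered closure onto the digonal ketenium carbon in which C3=C4 ends up endocyclic and the C=O+ π bond that is broken is exocyclic (formally 6-exo-dig). The only new stereocentre, C2 (R), is set in the C2–C3 bond formation by the chiral anion, which should shield one face of the ion pair (pure catalyst control, since ionisation erases the acetal stereocentre), and the catalyst antipode that gives 2R must be fixed in a first run. Regioselectivity of the alkyne addition follows from the polarisation of the ynol ether, and regioselectivity of the ring closure is not in question because the two carbons ortho to O1 in 12 are equivalent by symmetry. Chemoselectivity for C4a over methanol in capturing the ketenium ion should be secured by intramolecularity and by the trioxygenated ring A, helped by the sieves that sequester methanol, while low temperature and dilution disfavour intermolecular arene alkylation.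

Step 8
Reactants: 14 (2R)-2-[4-(benzyloxy)phenyl]-6-[2-(benzyloxy)benzyl]-4-ethoxy-5,7-dimethoxy-2H-chromene
Product: 15 (2R)-2-[4-(benzyloxy)phenyl]-6-[2-(benzyloxy)benzyl]-5,7-dimethoxy-2,3-dihydro-4H-chromen-4-one
Conditions: 1 M aq HCl, THF, 0 °C → rt
Reagents that add atoms: water, O
Why: Acid-catalysed hydrolysis of the enol ether (protonation at C3, hydration at C4, loss of ethanol); C2 takes no part, and dilute acid, unlike base, should not open ring C to the chalcone.

Step 9
Reactants: 15 (2R)-2-[4-(benzyloxy)phenyl]-6-[2-(benzyloxy)benzyl]-5,7-dimethoxy-2,3-dihydro-4H-chromen-4-one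
Product: 16 (+)-methylphelligrin A, (2R)-5-hydroxy-6-(2-hydroxybenzyl)-2-(4-hydroxyphenyl)-7-methoxy-2,3-dihydro-4H-chromen-4-one
Conditions: BCl3, C6HMe5, CH2Cl2, −78 → 0 °C; then H2O, 0 °C
Reagents that add atoms: none
Why: Lewis-acid ether cleavage: BCl3 should remove both aryl benzyl ethers at low temperature, with pentamethylbenzene capturing the benzyl cations by Friedel–Crafts alkylation, and on warming cleave only the C5 methyl ether, whose oxygen sits with the C4 carbonyl in a six-membered boron chelate, so that the C7 methoxy group and the C2 stereocentre are retained.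

Compound list
1 | 4-hydroxy-2,6-dimethoxybenzaldehyde | O=Cc1c(OC)cc(O)cc1OC | starting material
2 | 2,6-dimethoxy-4-{[tri(propan-2-yl)silyl]oxy}benzaldehyde | O=Cc1c(OC)cc(O[Si](C(C)C)(C(C)C)C(C)C)cc1OC | intermediate
3 | 1-(benzyloxy)-2-bromobenzene | Brc1ccccc1OCc1ccccc1 | starting material
4 | [2-(benzyloxy)phenyl]magnesium bromide | Br[Mg]c1ccccc1OCc1ccccc1 | intermediate
5 | rac-[2-(benzyloxy)phenyl](2,6-dimethoxy-4-{[tri(propan-2-yl)silyl]oxy}phenyl)methanol | OC(c1ccccc1OCc1ccccc1)c1c(OC)cc(O[Si](C(C)C)(C(C)C)C(C)C)cc1OC | intermediate
6 | {4-[2-(benzyloxy)benzyl]-3,5-dimethoxyphenoxy}tri(propan-2-yl)silane | COc1cc(O[Si](C(C)C)(C(C)C)C(C)C)cc(OC)c1Cc1ccccc1OCc1ccccc1 | intermediate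
7 | 4-[2-(benzyloxy)benzyl]-3,5-dimethoxyphenol | COc1cc(O)cc(OC)c1Cc1ccccc1OCc1ccccc1 | intermediate
8 | 4-(benzyloxy)benzaldehyde | O=Cc1ccc(OCc2ccccc2)cc1 | starting material
9 | 1-(benzyloxy)-4-(dimethoxymethyl)benzene | COC(OC)c1ccc(OCc2ccccc2)cc1 | intermediate
10 | rac-1-(benzyloxy)-4-[chloro(methoxy)methyl]benzene | COC(Cl)c1ccc(OCc2ccccc2)cc1 | intermediate
11 | sodium 4-[2-(benzyloxy)benzyl]-3,5-dimethoxyphenolate | [Na+].[O-]c1cc(OC)c(Cc2ccccc2OCc2ccccc2)c(OC)c1 | intermediate
12 | rac-1-(benzyloxy)-4-[{4-[2-(benzyloxy)benzyl]-3,5-dimethoxyphenoxy}(methoxy)methyl]benzene | COC(Oc1cc(OC)c(Cc2ccccc2OCc2ccccc2)c(OC)c1)c1ccc(OCc2ccccc2)cc1 | intermediate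
13 | ethoxyacetylene | C#COCC | starting material
14 | (2R)-2-[4-(benzyloxy)phenyl]-6-[2-(benzyloxy)benzyl]-4-ethoxy-5,7-dimethoxy-2H-chromene | CCOC1=C[C@H](c2ccc(OCc3ccccc3)cc2)Oc2cc(OC)c(Cc3ccccc3OCc3ccccc3)c(OC)c21 | intermediate
15 | (2R)-2-[4-(benzyloxy)phenyl]-6-[2-(benzyloxy)benzyl]-5,7-dimethoxy-2,3-dihydro-4H-chromen-4-one | COc1cc2c(c(OC)c1Cc1ccccc1OCc1ccccc1)C(=O)C[C@H](c1ccc(OCc3ccccc3)cc1)O2 | intermediate
16 | (+)-methylphelligrin A, (2R)-5-hydroxy-6-(2-hydroxybenzyl)-2-(4-hydroxyphenyl)-7-methoxy-2,3-dihydro-4H-chromen-4-one | COc1cc2c(c(O)c1Cc1ccccc1O)C(=O)C[C@H](c1ccc(O)cc1)O2 | target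

Total step count: 9. Longest linear sequence: 8 steps (steps 1, 2, 3, 4, 6, 7, 8, 9); step 5 is a one-step side branch.

Steps most likely to fail

Step 7 (Proposed new method). Several processes could defeat it:
- ionisation in the wrong sense (loss of the phenol instead of methanol), followed by crossover or C-alkylation;
- addition of the chiral acid or of methanol to the ynol ether, which ties up the catalyst and consumes the alkyne;
- capture of the ketenium ion by methanol instead of C4a;
- intermolecular arene alkylation by the oxocarbenium ion;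
- weak facial discrimination by the anion;
- erosion of the C2 configuration by acid-induced C2–O1 ionisation of the product.

The fallback uses known chemistry, sets out from 7 and comes back to the route at 15. Ortho C-acetylation of 7 under Vilsmeier–Haack conditions (N,N-dimethylacetamide, POCl3, then aqueous hydrolysis; the two ortho carbons are equivalent) should give 1-{3-[2-(benzyloxy)benzyl]-6-hydroxy-2,4-dimethoxyphenyl}ethan-1-one F1. Condensation with N,N-dimethylformamide dimethyl acetal should give (2E)-1-{3-[2-(benzyloxy)benzyl]-6-hydroxy-2,4-dimethoxyphenyl}-3-(dimethylamino)prop-2-en-1-one F2. Aqueous HCl should close this, with loss of dimethylamine, to 6-[2-(benzyloxy)benzyl]-5,7-dimethoxy-4H-chromen-4-one F3. Enantioselective conjugate addition of 4-(benzyloxy)phenylboronic acid (OB(O)c1ccc(OCc2ccccc2)cc1) to F3 would then set C2 under ligand control and deliver 15. The catalyst would be Pd(OCOCF3)2 with a chiral 4-tert-butyl-2-(pyridin-2-yl)-4,5-dihydro-1,3-oxazole ligand (NH4PF6, H2O, ClCH2CH2Cl, 60 °C), using the ligand antipode that gives 2R.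

Step 6. The ionised chloro ether may collapse to aldehyde and chloromethane before it meets the phenoxide, the ambident phenoxide may be alkylated at carbon instead of oxygen, and the acetal may hydrolyse during isolation. The fallback avoids the chloro ether altogether: acid-catalysed acetal exchange between 7 and 9 (pyridinium p-toluenesulfonate as catalyst, CH2Cl2 at reflux, methanol removed continuously on 5 Å molecular sieves). It sets out from 7 and 9, comes back at 12 and forms no new compound (F0).

Step 9. Discrimination between the C5 and C7 methyl ethers may be incomplete, benzyl cations may re-alkylate the electron-rich rings, and the Lewis acid may open ring C with loss of configuration at C2. The fallback sets out from 15 and comes back at 16 by two orthogonal stages. Hydrogenolysis (H2, Pd/C, EtOAc, rt) should remove both benzyl groups without any Lewis acid and give (2R)-2-(4-hydroxyphenyl)-6-(2-hydroxybenzyl)-5,7-dimethoxy-2,3-dihydro-4H-chromen-4-one F4. Chelation-controlled monodemethylation at C5 with MgI2·OEt2 (THF, mild warming) should then give 16.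

Further compounds
F1 | step 7 | 1-{3-[2-(benzyloxy)benzyl]-6-hydroxy-2,4-dimethoxyphenyl}ethan-1-one | CC(=O)c1c(O)cc(OC)c(Cc2ccccc2OCc2ccccc2)c1OC
F2 | step 7 | (2E)-1-{3-[2-(benzyloxy)benzyl]-6-hydroxy-2,4-dimethoxyphenyl}-3-(dimethylamino)prop-2-en-1-one | CN(C)/C=C/C(=O)c1c(O)cc(OC)c(Cc2ccccc2OCc2ccccc2)c1OC
F3 | step 7 | 6-[2-(benzyloxy)benzyl]-5,7-dimethoxy-4H-chromen-4-one | COc1cc2occc(=O)c2c(OC)c1Cc1ccccc1OCc1ccccc1
F0 | step 6 | none | none
F4 | step 9 | (2R)-2-(4-hydroxyphenyl)-6-(2-hydroxybenzyl)-5,7-dimethoxy-2,3-dihydro-4H-chromen-4-one | COc1cc2c(c(OC)c1Cc1ccccc1O)C(=O)C[C@H](c1ccc(O)cc1)O2
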